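## Retrosynthetic overview

1. Target ⇒ all-trans indane 25 by O–Tf cleavage and hydrogenolysis of seven O-benzyl groups. The indane is the last ring formed, closed by a cationic Friedel–Crafts C1–C7a bond formation from 1,4-diol 24.
2. 24 ⇒ all-cis α-aryl-γ-butyrolactone 21. Its C=O carbon becomes indane C1 (DIBAL-H, then ArMgBr 22).
3. 21 ⇒ Pd enolate arylation (the C2–aryl bond) of cis-lactone 6 by bromodihydrobenzofuran 19, then kinetic protonation.
4. Key step: 6 ⇒ enal 3 + aldehyde 5. A carbene-bound homoenolate joins the enal β-carbon to the aldehyde carbon (both natural acceptor sites). This makes the C3–CH(OH) bond and sets both of its stereocentres at once.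
5. 19 ⇒ o-quinone methide 18 + chiral benzylic sulfonium ylide 17 ([4+1]). Ring order: the temporary butyrolactone and the dihydrobenzofuran are made in parallel, and the indane comes last.

**Abbreviations:** Bn = benzyl; Tf = CF3SO2; "DHB-4-yl" = (2R,3R)-6-(benzyloxy)-2-[4-(benzyloxy)phenyl]-3-[3,5-bis(benzyloxy)phenyl]-2,3-dihydro-1-benzofuran-4-yl.

**Assumption:** the antipode written for the triazolium precatalyst is taken to be the one that gives the drawn configuration, and the isothiocineole enantiomer is to be whichever delivers (2R,3R)-19; both antipodes of each are available.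

## Route

Step 1
Reactants: 1 3,5-bis(benzyloxy)benzaldehyde; 2 (triphenylphosphoranylidene)acetaldehyde
Product: 3 (E)-3-[3,5-bis(benzyloxy)phenyl]prop-2-enal
Conditions: PhMe, 80 °C
Reagents that add atoms: none
Why: Wittig olefination with the carbonyl-stabilised ylide gives the (E)-enal under thermodynamic control, and no stereocentre is formed.

Step 2
Reactants: 4 4-hydroxybenzaldehyde
Product: 5 4-formylphenyl trifluoromethanesulfonate
Conditions: Tf2O, pyridine, CH2Cl2, 0 °C
Reagents that add atoms: trifluoromethanesulfonic anhydride, O=S(=O)(OS(=O)(=O)C(F)(F)F)C(F)(F)F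
Why: Simple O-sulfonylation of the phenol; the triflate makes the aldehyde electrophilic enough for step 3 and later prevents ionisation of the neighbouring carbinol in step 11.

Step 3 (key step)
Reactants: 3 (E)-3-[3,5-bis(benzyloxy)phenyl]prop-2-enal; 5 4-formylphenyl trifluoromethanesulfonate
Product: 6 (4S,5S)-4-[3,5-bis(benzyloxy)phenyl]-5-[4-(triflyloxy)phenyl]oxolan-2-one (4,5-cis)
Conditions: (5aS,10bR)-N-mesityl aminoindanol-derived triazolium BF4 (10 mol %), DBU (10 mol %), LiCl (1 equiv), THF, rt, slow addition of 3 to 5 (2 equiv)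
Reagents that add atoms: none
Why: Proposed new method: the carbene adds to enal 3 to give the extended Breslow intermediate, a homoenolate (d3) whose β-carbon, normally an acceptor site, attacks the equally electrophilic carbonyl carbon of activated aldehyde 5, after which tautomerisation to the acyl azolium and lactonisation by the new alkoxide release the catalyst; the 4,5-cis outcome is that of the known achiral imidazolylidene-catalysed enal/ArCHO γ-butyrolactone annulation, and absolute control (4S,5S) is expected because the aminoindanol triazolylidene shields one homoenolate face while Li+ ties the aldehyde to the enol oxygen, the closest known cases being the highly enantioselective carbene/Lewis-acid homoenolate annulations of isatins, α-keto esters and acyl phosphonates.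

Step 4
Reactants: 7 5-bromobenzene-1,3-diol
Product: 8 2-bromo-4,6-dihydroxybenzaldehyde
Conditions: POCl3, DMF, MeCN, 0 °C → rt; then H2O, 50 °C
Reagents that add atoms: N,N-dimethylformamide, CN(C)C=O; water, O
Why: Vilsmeier–Haack formylation goes to the position ortho to one OH and para to the other (as with orcinol), the two such positions being equivalent by symmetry.

Step 5
Reactants: 8 2-bromo-4,6-dihydroxybenzaldehyde
Product: 9 4-(benzyloxy)-2-bromo-6-hydroxybenzaldehyde
Conditions: BnBr (1.05 equiv), CsHCO3, MeCN, 80 °C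
Reagents that add atoms: benzyl bromide, BrCc1ccccc1
Why: Williamson etherification is selective for the para OH because the ortho OH is hydrogen-bonded to the aldehyde and is not deprotonated by the weak base.

Step 6
Reactants: 9 4-(benzyloxy)-2-bromo-6-hydroxybenzaldehyde; 10 1,3-bis(benzyloxy)-5-bromobenzene
Product: 13 racemic sulfone 5-(benzyloxy)-2-{[3,5-bis(benzyloxy)phenyl](4-methylbenzenesulfonyl)methyl}-3-bromophenol, via aryl Grignard 11 (not isolated), via benzhydrol 12 (not isolated)
Conditions: 10, Mg, THF, reflux; add 9 (0.45 equiv), −20 → 0 °C; aq. quench; crude 12, TolSO2H, CH2Cl2, rt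
Reagents that add atoms: p-toluenesulfinic acid, Cc1ccc(cc1)S(=O)O (magnesium, [Mg], ends up only in 11)
Why: Grignard 1,2-addition (the first equivalent only deprotonates the phenol) is followed by SN1-type sulfinate substitution of the very easily ionised ortho,para-dioxygenated benzhydrol, and the racemic centre formed is erased again in step 8.

Step 7
Reactants: 14 isothiocineole; 15 1-(benzyloxy)-4-(bromomethyl)benzene
Product: 16 S-[4-(benzyloxy)benzyl]isothiocineolium triflate (single diastereomer at sulfur)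
Conditions: LiOTf, CH2Cl2/H2O, rt
Reagents that add atoms: lithium trifluoromethanesulfonate, [Li+].[O-]S(=O)(=O)C(F)(F)F
Why: SN2 S-alkylation takes place on the less hindered sulfur lone pair of the rigid bicycle, and anion exchange to the non-nucleophilic triflate makes it irreversible.

Step 8
Reactants: 13 racemic sulfone; 16 sulfonium triflate of the appropriate hand
Product: 19 (2R,3R)-6-(benzyloxy)-2-[4-(benzyloxy)phenyl]-3-[3,5-bis(benzyloxy)phenyl]-4-bromo-2,3-dihydro-1-benzofuran (trans), via sulfonium ylide 17 (not isolated), via o-quinone methide 18 (not isolated)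
Conditions: Cs2CO3 (3 equiv), MeCN/CH2Cl2, −20 → 0 °C
Reagents that add atoms: none
Why: Proposed new method: base expels sulfinate from 13 to give o-quinone methide 18 and deprotonates 16 to the semi-stabilised ylide 17, whose carbon adds through its only open face (the other is blocked by the bicyclic sulfide) to the methide carbon in the anti-betaine mode, and the phenoxide then displaces the sulfide in a 5-exo-tet SN2 step to give the trans-(2R,3R) ring; the closest known reactions are the racemic trans-selective [4+1] annulation of o-quinone methides from 2-(sulfonylmethyl)phenols with carbonyl-stabilised sulfur ylides and the highly enantioselective epoxidations, aziridinations and cyclopropanations of benzylic isothiocineole ylides.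

Step 9
Reactants: 6 cis-lactone; 19 bromodihydrobenzofuran
Product: 21 (3R,4S,5S)-3-(DHB-4-yl)-4-[3,5-bis(benzyloxy)phenyl]-5-[4-(triflyloxy)phenyl]oxolan-2-one (all-cis), via lithium enolate 20 (not isolated)
Conditions: LiHMDS (2.3 equiv), Pd(dba)2 (5 mol %), P(t-Bu)3 (10 mol %), PhMe, rt → 50 °C; then −78 °C, AcOH/THF
Reagents that add atoms: none
Why: Palladium-catalysed (Buchwald–Hartwig type) enolate α-arylation, in which Pd/P(t-Bu)3 inserts into C–Br in preference to C–OTf, leaves the more acidic product as its planar enolate 20, and kinetic protonation from the face opposite the two cis aryl groups at C4 and C5 places the new aryl group on their face and sets (3R).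

Step 10
Reactants: 21 all-cis lactone; 22 [4-(benzyloxy)phenyl]magnesium bromide (commercial THF solution)
Product: 24 (1S,2S,3R)-4-[4-(benzyloxy)phenyl]-2-[3,5-bis(benzyloxy)phenyl]-3-(DHB-4-yl)-1-[4-(triflyloxy)phenyl]butane-1,4-diol (epimer mixture at C4), via lactol 23 (not isolated)
Conditions: DIBAL-H (1.1 equiv), CH2Cl2, −78 °C; then 22 (3 equiv), THF, −78 → 0 °C; Rochelle salt
Reagents that add atoms: none
Why: One-pot lactone semi-reduction/Grignard 1,2-addition: DIBAL-H stops at the aluminium lactolate, and the Grignard reagent traps the open α-aryl aldehyde as soon as it is released on warming, so the base-labile C3 centre has no time to epimerise, while the new carbinol centre is an inconsequential mixture because it is ionised in step 11.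

Step 11
Reactants: 24 diol
Product: 25 4-{(S)-[(1S,2R,3S)-4,6-bis(benzyloxy)-3-[4-(benzyloxy)phenyl]-2-(DHB-4-yl)-2,3-dihydro-1H-inden-1-yl](hydroxy)methyl}phenyl triflate (all-trans indane; in the target-SMILES numbering C1 carries the 4-BnO-phenyl group, C2 the DHB-4-yl group and C3 the carbinol side chain, with descriptors 1S,2R,3S in that numbering too)
Conditions: Bi(OTf)3 (5 mol %), CH2Cl2/MeNO2, −20 → 0 °C
Reagents that add atoms: none
Why: Intramolecular Friedel–Crafts alkylation in which only the p-benzyloxybenzylic alcohol ionises (the other carbinol is deactivated by the 4-TfO-aryl group, and any tetrahydrofuran formed by O-capture re-ionises at the same carbon), the cation is captured in a five-ring closure by an ortho/para-activated position of the 3,5-bis(benzyloxy)phenyl ring, and the aryl group at the new centre settles anti to the neighbouring aryl group, giving the all-trans indane from both carbinol epimers, as in known cationic indane closures of stilbene dimers.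

Step 12
Reactants: 25 indane triflate
Product: 27 target CNP0175860.1, via heptabenzyl phenol 26 (not isolated)
Conditions: Et4NOH (aq), 1,4-dioxane, rt; AcOH to pH 6; then H2 (1 atm), 10 % Pd/C, MeOH, rt
Reagents that add atoms: none
Why: Hydroxide attacks the sulfur of the aryl triflate (S–O cleavage, known aryl triflate deprotection), and buffered neutral hydrogenolysis then removes the seven phenolic benzyl ethers faster than it touches the secondary benzylic alcohol or the dihydrobenzofuran C–O bond, so no stereocentre is affected.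

## Compound list

1 | 3,5-bis(benzyloxy)benzaldehyde | O=Cc1cc(OCc2ccccc2)cc(OCc2ccccc2)c1 | starting material
2 | (triphenylphosphoranylidene)acetaldehyde | O=CC=P(c1ccccc1)(c1ccccc1)c1ccccc1 | starting material
3 | (E)-3-[3,5-bis(benzyloxy)phenyl]prop-2-enal | O=C/C=C/c1cc(OCc2ccccc2)cc(OCc2ccccc2)c1 | intermediate
4 | 4-hydroxybenzaldehyde | O=Cc1ccc(O)cc1 | starting material
5 | 4-formylphenyl trifluoromethanesulfonate | O=Cc1ccc(OS(=O)(=O)C(F)(F)F)cc1 | intermediate
6 | (4S,5S)-4-[3,5-bis(benzyloxy)phenyl]-5-[4-(triflyloxy)phenyl]oxolan-2-one (cis) | O=C1C[C@@H](c2cc(OCc3ccccc3)cc(OCc3ccccc3)c2)[C@@H](c2ccc(OS(=O)(=O)C(F)(F)F)cc2)O1 | intermediate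
7 | 5-bromobenzene-1,3-diol | Oc1cc(O)cc(Br)c1 | starting material
8 | 2-bromo-4,6-dihydroxybenzaldehyde | O=Cc1c(O)cc(O)cc1Br | intermediate
9 | 4-(benzyloxy)-2-bromo-6-hydroxybenzaldehyde | O=Cc1c(O)cc(OCc2ccccc2)cc1Br | intermediate
10 | 1,3-bis(benzyloxy)-5-bromobenzene | Brc1cc(OCc2ccccc2)cc(OCc2ccccc2)c1 | starting material
11 | [3,5-bis(benzyloxy)phenyl]magnesium bromide | Br[Mg]c1cc(OCc2ccccc2)cc(OCc2ccccc2)c1 | intermediate (not isolated)
12 | 5-(benzyloxy)-2-{[3,5-bis(benzyloxy)phenyl](hydroxy)methyl}-3-bromophenol (racemic) | OC(c1cc(OCc2ccccc2)cc(OCc2ccccc2)c1)c1c(O)cc(OCc2ccccc2)cc1Br | intermediate (not isolated)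
13 | 5-(benzyloxy)-2-{[3,5-bis(benzyloxy)phenyl](4-methylbenzenesulfonyl)methyl}-3-bromophenol (racemic) | Cc1ccc(cc1)S(=O)(=O)C(c1cc(OCc2ccccc2)cc(OCc2ccccc2)c1)c1c(O)cc(OCc2ccccc2)cc1Br | intermediate
14 | 4,7,7-trimethyl-6-thiabicyclo[3.2.1]octane (isothiocineole, one enantiomer; the SMILES of 14, 16 and 17 omit its stereocentres) | CC1CCC2CC1SC2(C)C | starting material
15 | 1-(benzyloxy)-4-(bromomethyl)benzene | BrCc1ccc(OCc2ccccc2)cc1 | starting material
16 | S-[4-(benzyloxy)benzyl]isothiocineolium triflate (benzyl on the less hindered sulfur lone pair; S-configuration not encoded) | CC1CCC2CC1[S+](Cc1ccc(OCc3ccccc3)cc1)C2(C)C.[O-]S(=O)(=O)C(F)(F)F | intermediate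
17 | 4-(benzyloxy)benzylide of isothiocineole (sulfonium ylide) | CC1CCC2CC1[S+]([CH-]c1ccc(OCc3ccccc3)cc1)C2(C)C | intermediate (not isolated)
18 | 3-(benzyloxy)-6-[3,5-bis(benzyloxy)benzylidene]-5-bromocyclohexa-2,4-dien-1-one (o-quinone methide) | O=C1C=C(OCc2ccccc2)C=C(Br)C1=Cc1cc(OCc2ccccc2)cc(OCc2ccccc2)c1 | intermediate (not isolated)
19 | (2R,3R)-6-(benzyloxy)-2-[4-(benzyloxy)phenyl]-3-[3,5-bis(benzyloxy)phenyl]-4-bromo-2,3-dihydro-1-benzofuran | Brc1cc(OCc2ccccc2)cc2c1[C@@H](c1cc(OCc3ccccc3)cc(OCc3ccccc3)c1)[C@H](c1ccc(OCc3ccccc3)cc1)O2 | intermediate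
20 | lithium enolate of the α-arylated lactone | [Li+].[O-]C1=C(c2cc(OCc3ccccc3)cc3c2[C@@H](c2cc(OCc4ccccc4)cc(OCc4ccccc4)c2)[C@H](c2ccc(OCc4ccccc4)cc2)O3)[C@@H](c2cc(OCc3ccccc3)cc(OCc3ccccc3)c2)[C@@H](c2ccc(OS(=O)(=O)C(F)(F)F)cc2)O1 | intermediate (not isolated)
21 | (3R,4S,5S)-3-(DHB-4-yl)-4-[3,5-bis(benzyloxy)phenyl]-5-[4-(triflyloxy)phenyl]oxolan-2-one (all-cis) | O=C1[C@@H](c2cc(OCc3ccccc3)cc3c2[C@@H](c2cc(OCc4ccccc4)cc(OCc4ccccc4)c2)[C@H](c2ccc(OCc4ccccc4)cc2)O3)[C@@H](c2cc(OCc3ccccc3)cc(OCc3ccccc3)c2)[C@@H](c2ccc(OS(=O)(=O)C(F)(F)F)cc2)O1 | intermediate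
22 | [4-(benzyloxy)phenyl]magnesium bromide | Br[Mg]c1ccc(OCc2ccccc2)cc1 | starting material
23 | lactol of 21 (formed as its aluminium alkoxide; anomeric centre undefined) | OC1[C@@H](c2cc(OCc3ccccc3)cc3c2[C@@H](c2cc(OCc4ccccc4)cc(OCc4ccccc4)c2)[C@H](c2ccc(OCc4ccccc4)cc2)O3)[C@@H](c2cc(OCc3ccccc3)cc(OCc3ccccc3)c2)[C@@H](c2ccc(OS(=O)(=O)C(F)(F)F)cc2)O1 | intermediate (not isolated)
24 | (1S,2S,3R)-1,4-diol (C4 epimer mixture) | OC(c1ccc(OCc2ccccc2)cc1)[C@@H](c1cc(OCc2ccccc2)cc2c1[C@@H](c1cc(OCc3ccccc3)cc(OCc3ccccc3)c1)[C@H](c1ccc(OCc3ccccc3)cc1)O2)[C@@H](c1cc(OCc2ccccc2)cc(OCc2ccccc2)c1)[C@H](O)c1ccc(OS(=O)(=O)C(F)(F)F)cc1 | intermediate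
25 | heptabenzyl all-trans indane, carbinol (S), 4-triflyloxyphenyl on the carbinol | c5ccccc5COc1ccc([C@H]2c3c(OCc5ccccc5)cc(OCc5ccccc5)cc3[C@@H]([C@H](O)c3ccc(OS(=O)(=O)C(F)(F)F)cc3)[C@@H]2c2cc(OCc5ccccc5)cc3c2[C@@H](c2cc(OCc5ccccc5)cc(OCc5ccccc5)c2)[C@H](c2ccc(OCc5ccccc5)cc2)O3)cc1 | intermediate
26 | heptabenzyl ether of the target (free 4-hydroxyphenyl on the carbinol) | c5ccccc5COc1ccc([C@H]2c3c(OCc5ccccc5)cc(OCc5ccccc5)cc3[C@@H]([C@H](O)c3ccc(O)cc3)[C@@H]2c2cc(OCc5ccccc5)cc3c2[C@@H](c2cc(OCc5ccccc5)cc(OCc5ccccc5)c2)[C@H](c2ccc(OCc5ccccc5)cc2)O3)cc1 | intermediate (not isolated)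
27 | CNP0175860.1 | Oc1ccc([C@H]2c3c(O)cc(O)cc3[C@@H]([C@H](O)c3ccc(O)cc3)[C@@H]2c2cc(O)cc3c2[C@@H](c2cc(O)cc(O)c2)[C@H](c2ccc(O)cc2)O3)cc1 | target

## Step count and risks

Total step count: 12.
Longest linear sequence: 8 (steps 4, 5, 6, 8, 9, 10, 11, 12).

**Step 3.** The risks are low ee, enal self-annulation and benzoin formation. The fallback keeps the same bond construction but takes the stereocontrol out of the catalyst. It sets out from 3 and 5. The known cis-selective achiral IMes·HCl/DBU system gives 6 as a racemate, that is, together with its mirror image, the (4R,5R)-lactone F1. AlMe3-mediated aminolysis of the mixture by (S)-1-phenylethylamine gives the (3S,4S)-γ-hydroxy amide F2. From F1 it gives the diastereomeric (3R,4R)-γ-hydroxy amide F3. The two amides are separated by crystallisation or chromatography. Warming F2 with TsOH in toluene relactonises it and returns to 6. This is acyl substitution only, because the triflate-deactivated carbinol does not ionise.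

**Step 8.** The risks are that the benzylic ylide does not engage the o-quinone methide cleanly, or that the ee is low. The fallback forms the C2–C3 bond by carbene C–H insertion instead, and sets out from 9.
- K2CO3/DMF alkylation by 15 gives the ether aldehyde F4.
- Addition of 11 gives the diaryl carbinol F5.
- Dess–Martin oxidation gives the benzophenone F6.
- N2H4·H2O/AcOH gives the hydrazone F7.
- MnO2 gives the diaryldiazomethane F8.
- With Rh2(PTAD)4 (1 mol %), F8 undergoes enantioselective donor/donor-carbene 1,5 C–H insertion into the ArCH2–O group to give the cis-(2S,3R)-dihydrobenzofuran F9.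
- Catalytic BF3·OEt2 epimerises C2 through the p-benzyloxybenzyl cation and returns to trans 19.

**Step 9.** The risks are the hindered aryl bromide and hindered enolate, and strong base near the dihydrobenzofuran. The fallback inverts the roles of the coupling partners and sets out from 6 and 19. LiHMDS/TMSCl followed by NBS converts 6 into the α-bromolactone F10. Rieke zinc converts 19 into the arylzinc bromide F11. A nickel/pybox-catalysed Negishi arylation then gives the 3,4-trans lactone F12. This coupling activates the α-bromide by a radical pathway, needs no strong base and is less sensitive to bulk. LiHMDS at −78 °C converts F12 into enolate 20, where the route is rejoined for the kinetic protonation to 21.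

## Further compounds

F1 | step 3 | (4R,5R)-4-[3,5-bis(benzyloxy)phenyl]-5-[4-(triflyloxy)phenyl]oxolan-2-one (mirror image of 6) | O=C1C[C@H](c2cc(OCc3ccccc3)cc(OCc3ccccc3)c2)[C@H](c2ccc(OS(=O)(=O)C(F)(F)F)cc2)O1
F2 | step 3 | (3S,4S)-3-[3,5-bis(benzyloxy)phenyl]-4-hydroxy-N-[(1S)-1-phenylethyl]-4-[4-(triflyloxy)phenyl]butanamide | O=C(C[C@@H](c1cc(OCc2ccccc2)cc(OCc2ccccc2)c1)[C@@H](c1ccc(OS(=O)(=O)C(F)(F)F)cc1)O)N[C@@H](C)c1ccccc1
F3 | step 3 | (3R,4R)-3-[3,5-bis(benzyloxy)phenyl]-4-hydroxy-N-[(1S)-1-phenylethyl]-4-[4-(triflyloxy)phenyl]butanamide | O=C(C[C@H](c1cc(OCc2ccccc2)cc(OCc2ccccc2)c1)[C@H](c1ccc(OS(=O)(=O)C(F)(F)F)cc1)O)N[C@@H](C)c1ccccc1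
F4 | step 8 | 4-(benzyloxy)-2-{[4-(benzyloxy)phenyl]methoxy}-6-bromobenzaldehyde | O=Cc1c(OCc2ccc(OCc3ccccc3)cc2)cc(OCc2ccccc2)cc1Br
F5 | step 8 | [4-(benzyloxy)-2-{[4-(benzyloxy)phenyl]methoxy}-6-bromophenyl][3,5-bis(benzyloxy)phenyl]methanol (racemic) | OC(c1cc(OCc2ccccc2)cc(OCc2ccccc2)c1)c1c(OCc2ccc(OCc3ccccc3)cc2)cc(OCc2ccccc2)cc1Br
F6 | step 8 | [4-(benzyloxy)-2-{[4-(benzyloxy)phenyl]methoxy}-6-bromophenyl][3,5-bis(benzyloxy)phenyl]methanone | O=C(c1cc(OCc2ccccc2)cc(OCc2ccccc2)c1)c1c(OCc2ccc(OCc3ccccc3)cc2)cc(OCc2ccccc2)cc1Br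
F7 | step 8 | hydrazone of F6 | NN=C(c1cc(OCc2ccccc2)cc(OCc2ccccc2)c1)c1c(OCc2ccc(OCc3ccccc3)cc2)cc(OCc2ccccc2)cc1Br
F8 | step 8 | diaryldiazomethane from F7 | [N-]=[N+]=C(c1cc(OCc2ccccc2)cc(OCc2ccccc2)c1)c1c(OCc2ccc(OCc3ccccc3)cc2)cc(OCc2ccccc2)cc1Br
F9 | step 8 | (2S,3R)-6-(benzyloxy)-2-[4-(benzyloxy)phenyl]-3-[3,5-bis(benzyloxy)phenyl]-4-bromo-2,3-dihydro-1-benzofuran (cis) | Brc1cc(OCc2ccccc2)cc2c1[C@@H](c1cc(OCc3ccccc3)cc(OCc3ccccc3)c1)[C@@H](c1ccc(OCc3ccccc3)cc1)O2
F10 | step 9 | (4S,5S-series) 3-bromo-4-[3,5-bis(benzyloxy)phenyl]-5-[4-(triflyloxy)phenyl]oxolan-2-one (C3 epimer mixture) | O=C1C(Br)[C@@H](c2cc(OCc3ccccc3)cc(OCc3ccccc3)c2)[C@@H](c2ccc(OS(=O)(=O)C(F)(F)F)cc2)O1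
F11 | step 9 | (DHB-4-yl)zinc bromide | Br[Zn]c1cc(OCc2ccccc2)cc2c1[C@@H](c1cc(OCc3ccccc3)cc(OCc3ccccc3)c1)[C@H](c1ccc(OCc3ccccc3)cc1)O2
F12 | step 9 | (3S,4S,5S)-3-(DHB-4-yl)-4-[3,5-bis(benzyloxy)phenyl]-5-[4-(triflyloxy)phenyl]oxolan-2-one (3,4-trans, 4,5-cis) | O=C1[C@H](c2cc(OCc3ccccc3)cc3c2[C@@H](c2cc(OCc4ccccc4)cc(OCc4ccccc4)c2)[C@H](c2ccc(OCc4ccccc4)cc2)O3)[C@@H](c2cc(OCc3ccccc3)cc(OCc3ccccc3)c2)[C@@H](c2ccc(OS(=O)(=O)C(F)(F)F)cc2)O1
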